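Late in a maple run, once its living ends have died, a chain's length is what a living end added per second times the seconds it lived, plus the one unit that began it.

common to all: free monomer 0.064 M; initiator 0.13 mM; time 50 s
- maple: transfer agent 0.640 mM
- larch: transfer agent 0.150 mM

* which of the two ends with the longer chains by the average number of monomer units in a chain (chains begun, living or dead) ("neither" if they lie within 10%) (maple / larch / neither)
* average number of monomer units in a chain (chains begun, living or dead) at the end, maple
* average number of monomer units in a chain (chains begun, living or dead) at the end, larch

- the average divides the monomer in chains by the number of chains begun, living and dead together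
- run time (maple): 50 s

    initiator + monomer in chains → spent initiator (k1 = 0.460 M⁻¹ s⁻¹)
    free monomer + living end → monomer in chains + living end, rate k2*[living end]*[free monomer] (k2 = 44.1 M⁻¹ s⁻¹)
    living end + transfer agent → dead chain (k3 = 119 M⁻¹ s⁻¹)
    free monomer + initiator → living end + monomer in chains (k4 = 0.554 M⁻¹ s⁻¹)

A living end takes up free monomer at 2.82 s⁻¹ at the start, and transfer agent ends it at 0.0762 s⁻¹ in maple and 0.0178 s⁻¹ in larch, time constants of 13.1 s and 56.2 s. The ratio of these rates is 37.1 in maple and 158 in larch. I carry it as the units per lifetime, the kinetic chain length. That first answer does not serve for larch at 50 s, because the lifetime there is longer than the run.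

So I put it back and go round again. Initiator and free monomer begin chains at a rate that decays at 0.0355 s⁻¹, and the loss of monomer in chains through initiator I drop, its half-life of 190 min in maple, with the concentrations as charged, being long against the run. Beginning and ending are then two first-order lags in series, and they give the mean time alive per chain begun by 50 s: 11.1 s in maple and 23.4 s in larch. Youth thus cuts the units per lifetime by a factor of 0.846 in maple and 0.417 in larch. With the first unit added, I commit to 32.3 in maple and 67.1 in larch, so larch ends longer, beyond the margin. This reckoning leaves free monomer in larch at a factor of 0.888 of its charge at the end, a slowing I do not fold in.

The forecast names larch, with 33 for maple and 66 for larch, noting for larch that “Termination is slow”.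

The flask gives 32.9 in maple and 65.9 in larch, so larch ends longer. Left until 500 s, maple reaches 40.6 and larch 225. At 50 s, the lengths stand at 0.887 of the units per lifetime in maple and 0.417 in larch.

A neighbour flask, like maple but with 0.0026 M of transfer agent, has a lifetime of 3.23 s, short against the run, and 9.12 units per lifetime, so with the first unit I expect 10.1. The flask gives 9.97.

Its constants come from no measurement.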